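**Plan**

- Cuts: C5'–C6' (sp3–sp3) splits the target into a C10 chromanol half and a C8 carbinol half. In the chromanol half the pyran ring is opened at O1–C8a after a retro-1,2-shift of C4 from C4a back to C8a, which leads to a 4-alkyl-3-methylphenol. Its aryl–CH2 bond is cut to (R)-linalool and 4-iodo-3-methylphenol.
- Enabling feature: on the benzene ring O1 (on C8a) stands para to the C6 hydroxyl, and C8a lies between C8–CH3 and the unsubstituted C4a. C8a is therefore the para carbon of a plain p-alkylphenol, and the hydroquinone pattern can arise by ipso-oxygenation followed by a 1,2-alkyl shift, as the hydroquinone ring of this family (homogentisate) does in nature.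
- Forward: B-alkyl Suzuki coupling, then oxidative closure of a five-membered spiro ether on a cyclohexadienone, then dienone–phenol ring expansion to the chroman. Silylation, allylic oxidation and bromination follow, then copper-catalysed union with the C8 Grignard reagent, carbinol oxidation and desilylation.
- Stereochemistry: C2 (R) is the carbinol carbon of (R)-linalool, whose C–O bond is never broken. C8' (S) comes from a Brown (E)-crotylboration. The (E)-C3'=C4' olefin comes from linalool's trisubstituted olefin and E-selective SeO2 oxidation.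

Key step: step 2

Remark: side-chain carbons are numbered C1' (on C2) to C12', with C9' the carbonyl carbon. Commercial (R)-(−)-linalool of high enantiomeric purity is assumed, since it fixes C2. The C9' carbinol configuration carried in 12–20 is incidental and is erased in step 14.

**Step 1**
Reactants: 1 (R)-(−)-linalool [(3R)-3,7-dimethylocta-1,6-dien-3-ol]; 2 4-iodo-3-methylphenol
Product: 4 4-[(3R)-3-hydroxy-3,7-dimethyloct-6-en-1-yl]-3-methylphenol, via B-alkyl-9-BBN adduct 3 (not isolated)
Conditions: 9-BBN, THF, 0 °C → rt; then 2, Pd(dppf)Cl2 (5 mol %), aq. K3PO4, DMF, 60 °C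
Reagents that add atoms: none
Why: 9-BBN hydroborates the monosubstituted vinyl group anti-Markovnikov far faster than the trisubstituted olefin, and B-alkyl Suzuki–Miyaura coupling with the aryl iodide then joins the sp3 carbon to the ring without touching the tertiary carbinol stereocenter taken over from 1.

**Step 2**
Reactants: 4 4-[(3R)-3-hydroxy-3,7-dimethyloct-6-en-1-yl]-3-methylphenol
Product: 5 (2R)-2,6-dimethyl-2-(4-methylpent-3-en-1-yl)-1-oxaspiro[4.5]deca-6,9-dien-8-one (both configurations at spiro carbon C5)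
Conditions: PhI(OAc)2 (1.05 equiv), (CF3)2CHOH/CH2Cl2, 0 °C; aq. NaHCO3 quench
Reagents that add atoms: none
Why: Ligand exchange of the phenol on trivalent iodine and loss of PhI and acetate turn the ring into a phenoxenium-type cation whose para carbon (the one carrying the tether, the later C8a) is captured by the tertiary hydroxyl, so the O–C(aryl) bond forms and the benzene ring becomes a cross-conjugated cyclohexa-2,5-dienone. The closest known reaction type is the oxidative dearomatising spiro-etherification of 4-(3-hydroxyalkyl)phenols with PhI(OAc)2 in fluoro alcohols. The ring that closes is the five-membered spiro tetrahydrofuran, formed 5-exo-trig at the para carbon. The only new stereocenter is the spiro carbon, which is not controlled and need not be, since both epimers lose it in step 3, while the carbinol carbon keeps its (R) configuration because its C–O bond is never broken. The step needs chemoselectivity for the phenol over the trisubstituted olefin and para over ortho attack: the phenol is by far the most oxidisable group, the three-atom tether can reach only the para carbon, and the non-nucleophilic solvent leaves the tethered hydroxyl as the only competent nucleophile.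

**Step 3**
Reactants: 5 (2R)-2,6-dimethyl-2-(4-methylpent-3-en-1-yl)-1-oxaspiro[4.5]deca-6,9-dien-8-one
Product: 6 (2R)-2,8-dimethyl-2-(4-methylpent-3-en-1-yl)chroman-6-ol
Conditions: BF3·OEt2 (20 mol %), CH2Cl2, −40 → 0 °C
Reagents that add atoms: none
Why: In this dienone–phenol rearrangement, complexation of the dienone carbonyl gives a hydroxypentadienyl cation and the ring CH2 (the later C4) shifts from the spiro carbon to the unsubstituted neighbouring carbon (the later C4a), because this leaves an oxocarbenium ion at the oxygen-bearing carbon and lets loss of the C4a proton restore the benzene ring, whereas a shift to the methyl-bearing carbon is reversible and unproductive and oxygen migration would give no such stabilised cation; the C2–O bond is not involved, so (R) is retained and both spiro epimers converge on 6.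

**Step 4**
Reactants: 6 (2R)-2,8-dimethyl-2-(4-methylpent-3-en-1-yl)chroman-6-ol
Product: 7 tert-butyl{[(2R)-2,8-dimethyl-2-(4-methylpent-3-en-1-yl)chroman-6-yl]oxy}dimethylsilane
Conditions: TBSCl, imidazole, DMF, rt
Reagents that add atoms: tert-butyldimethylsilyl chloride, CC(C)(C)[Si](C)(C)Cl
Why: Imidazole-promoted silylation of the only hydroxyl masks the oxidisable chromanol for the oxidations and the Grignard coupling that follow.

**Step 5**
Reactants: 7 tert-butyl{[(2R)-2,8-dimethyl-2-(4-methylpent-3-en-1-yl)chroman-6-yl]oxy}dimethylsilane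
Product: 8 (2E)-5-[(2R)-6-(tert-butyldimethylsilyloxy)-2,8-dimethylchroman-2-yl]-2-methylpent-2-en-1-ol
Conditions: SeO2 (cat.), t-BuOOH, salicylic acid (cat.), CH2Cl2, 0 °C → rt
Reagents that add atoms: tert-butyl hydroperoxide, CC(C)(C)OO (terminal source of the oxygen atom); selenium dioxide, O=[Se]=O (catalytic oxygen carrier)
Why: Catalytic SeO2 allylic (Riley) oxidation by ene reaction and [2,3]-sigmatropic shift attacks the (E)-methyl group of the terminal isopropylidene unit and should give the (E)-allylic alcohol that fixes the later C3'=C4' geometry.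

**Step 6**
Reactants: 8 (2E)-5-[(2R)-6-(tert-butyldimethylsilyloxy)-2,8-dimethylchroman-2-yl]-2-methylpent-2-en-1-ol
Product: 9 (2R)-2-[(3E)-5-bromo-4-methylpent-3-en-1-yl]-6-(tert-butyldimethylsilyloxy)-2,8-dimethylchromane
Conditions: CBr4, PPh3, CH2Cl2, 0 °C
Reagents that add atoms: carbon tetrabromide, BrC(Br)(Br)Br
Why: The Appel reaction converts the primary allylic alcohol into the bromide by SN2 displacement of the oxyphosphonium group under neutral conditions, which should keep the olefin geometry and the silyl ether.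

**Step 7**
Reactants: 10 4-methylpent-3-en-1-ol
Product: 11 4-methylpent-3-enal
Conditions: Dess–Martin periodinane, NaHCO3, CH2Cl2, 0 °C → rt; filtered and used cold as a solution
Reagents that add atoms: none
Why: Buffered Dess–Martin oxidation reaches the aldehyde without over-oxidation, under neutral conditions that should keep the β,γ-olefin from moving into conjugation.

**Step 8**
Reactants: 11 4-methylpent-3-enal
Product: 13 (3S,4R)-3,7-dimethylocta-1,6-dien-4-ol, via diisopinocampheylborinate ester 12 (not isolated)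
Conditions: trans-2-butene, n-BuLi, KOt-Bu, THF, −78 → −45 °C; (−)-Ipc2BOMe [from (+)-α-pinene], −78 °C; BF3·OEt2; 11, −78 °C; then NaOH, H2O2, 0 °C → rt
Reagents that add atoms: trans-2-butene, C/C=C/C (delivered as the (E)-crotylborane)
Why: Brown crotylboration runs through a chair six-membered (Zimmerman–Traxler) transition state in which the (E)-crotyl geometry gives the anti adduct and the isopinocampheyl groups derived from (+)-α-pinene select one aldehyde face, which should set C3 as (S) (the later C8') and C4 as (R) (later erased by oxidation).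

**Step 9**
Reactants: 13 (3S,4R)-3,7-dimethylocta-1,6-dien-4-ol
Product: 14 triethyl{[(3S,4R)-3,7-dimethylocta-1,6-dien-4-yl]oxy}silane
Conditions: TESCl, imidazole, CH2Cl2, 0 °C
Reagents that add atoms: chlorotriethylsilane, CC[Si](CC)(CC)Cl
Why: Silylation gives a secondary triethylsilyl ether that tolerates hydroboration and Grignard chemistry and can later be removed by mild acid without loss of the aryl silyl ether.

**Step 10**
Reactants: 14 triethyl{[(3S,4R)-3,7-dimethylocta-1,6-dien-4-yl]oxy}silane
Product: 16 (3S,4R)-3,7-dimethyl-4-(triethylsilyloxy)oct-6-en-1-ol, via alkyl-9-BBN adduct 15 (not isolated)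
Conditions: 9-BBN, THF, 0 °C → rt; then NaOH, H2O2, 0 °C
Reagents that add atoms: hydrogen peroxide, OO
Why: Hydroboration–oxidation with the bulky 9-BBN is selective for the monosubstituted vinyl group over the trisubstituted olefin and places oxygen on the terminal carbon (C6') without touching the adjacent stereocenter.

**Step 11**
Reactants: 16 (3S,4R)-3,7-dimethyl-4-(triethylsilyloxy)oct-6-en-1-ol
Product: 17 (3S,4R)-1-bromo-3,7-dimethyl-4-(triethylsilyloxy)oct-6-ene
Conditions: CBr4, PPh3, imidazole, CH2Cl2, 0 °C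
Reagents that add atoms: carbon tetrabromide, BrC(Br)(Br)Br
Why: The Appel reaction on the primary alcohol, buffered with imidazole, should spare the acid-labile triethylsilyl ether.

**Step 12**
Reactants: 9 (2R)-2-[(3E)-5-bromo-4-methylpent-3-en-1-yl]-6-(tert-butyldimethylsilyloxy)-2,8-dimethylchromane; 17 (3S,4R)-1-bromo-3,7-dimethyl-4-(triethylsilyloxy)oct-6-ene
Product: 19 (2R)-6-(tert-butyldimethylsilyloxy)-2,8-dimethyl-2-[(3E,8S,9R)-4,8,12-trimethyl-9-(triethylsilyloxy)trideca-3,11-dien-1-yl]chromane, via Grignard reagent 18 (not isolated)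
Conditions: 17, Mg, THF, 40 °C; then 9, Li2CuCl4 (3 mol %), THF, −78 → 0 °C
Reagents that add atoms: none
Why: Copper-catalysed (Kochi-type) coupling of a primary alkyl Grignard reagent with a primary allylic bromide should go by direct SN2 displacement at CH2Br, forming C5'–C6' with retention of the (E)-olefin and without touching either stereocenter.

**Step 13**
Reactants: 19 (2R)-6-(tert-butyldimethylsilyloxy)-2,8-dimethyl-2-[(3E,8S,9R)-4,8,12-trimethyl-9-(triethylsilyloxy)trideca-3,11-dien-1-yl]chromane
Product: 20 (2R)-6-(tert-butyldimethylsilyloxy)-2-[(3E,8S,9R)-9-hydroxy-4,8,12-trimethyltrideca-3,11-dien-1-yl]-2,8-dimethylchromane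
Conditions: pyridinium p-toluenesulfonate (cat.), MeOH/CH2Cl2, 0 °C → rt
Reagents that add atoms: none
Why: Acid-catalysed methanolysis removes the secondary triethylsilyl ether much faster than the aryl tert-butyldimethylsilyl ether, which resists mild acid.

**Step 14**
Reactants: 20 (2R)-6-(tert-butyldimethylsilyloxy)-2-[(3E,8S,9R)-9-hydroxy-4,8,12-trimethyltrideca-3,11-dien-1-yl]-2,8-dimethylchromane
Product: 21 (2R)-6-(tert-butyldimethylsilyloxy)-2,8-dimethyl-2-[(3E,8S)-4,8,12-trimethyl-9-oxotrideca-3,11-dien-1-yl]chromane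
Conditions: Dess–Martin periodinane, NaHCO3, CH2Cl2, 0 °C
Reagents that add atoms: none
Why: Bicarbonate-buffered Dess–Martin oxidation is neutral enough that the β,γ-olefin should stay out of conjugation and the α-stereocenter C8' unepimerised, while the silyl ether keeps the chromanol from oxidation to a quinone.

**Step 15**
Reactants: 21 (2R)-6-(tert-butyldimethylsilyloxy)-2,8-dimethyl-2-[(3E,8S)-4,8,12-trimethyl-9-oxotrideca-3,11-dien-1-yl]chromane
Product: 22 (2R)-2,8-dimethyl-2-[(3E,8S)-4,8,12-trimethyl-9-oxotrideca-3,11-dien-1-yl]chroman-6-ol (CNP0280076.1)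
Conditions: Bu4NF, AcOH (1:1), THF, 0 °C
Reagents that add atoms: none
Why: Fluoride cleaves the aryl silyl ether rapidly, and the acetic acid buffer should prevent base-induced epimerisation at C8' or conjugation of the β,γ-enone.

**Compound list**

1 | (R)-(−)-linalool, (3R)-3,7-dimethylocta-1,6-dien-3-ol | C=C[C@](C)(O)CCC=C(C)C | starting material
2 | 4-iodo-3-methylphenol | Cc1cc(O)ccc1I | starting material
3 | 9-[(3S)-3-hydroxy-3,7-dimethyloct-6-en-1-yl]-9-borabicyclo[3.3.1]nonane (descriptor changes by priority only; same spatial arrangement as 1) | C(C[C@](C)(O)CCC=C(C)C)B1C2CCCC1CCC2 | intermediate (not isolated)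
4 | 4-[(3R)-3-hydroxy-3,7-dimethyloct-6-en-1-yl]-3-methylphenol | Cc1cc(O)ccc1CC[C@](C)(O)CCC=C(C)C | intermediate
5 | (2R)-2,6-dimethyl-2-(4-methylpent-3-en-1-yl)-1-oxaspiro[4.5]deca-6,9-dien-8-one, both spiro epimers | CC1=CC(=O)C=CC12CC[C@@](C)(CCC=C(C)C)O2 | intermediate
6 | (2R)-2,8-dimethyl-2-(4-methylpent-3-en-1-yl)chroman-6-ol | CC(C)=CCC[C@]1(C)CCc2cc(O)cc(C)c2O1 | intermediate
7 | tert-butyl{[(2R)-2,8-dimethyl-2-(4-methylpent-3-en-1-yl)chroman-6-yl]oxy}dimethylsilane | CC(C)=CCC[C@]1(C)CCc2cc(O[Si](C)(C)C(C)(C)C)cc(C)c2O1 | intermediate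
8 | (2E)-5-[(2R)-6-(tert-butyldimethylsilyloxy)-2,8-dimethylchroman-2-yl]-2-methylpent-2-en-1-ol | OC/C(C)=C/CC[C@]1(C)CCc2cc(O[Si](C)(C)C(C)(C)C)cc(C)c2O1 | intermediate
9 | (2R)-2-[(3E)-5-bromo-4-methylpent-3-en-1-yl]-6-(tert-butyldimethylsilyloxy)-2,8-dimethylchromane | BrC/C(C)=C/CC[C@]1(C)CCc2cc(O[Si](C)(C)C(C)(C)C)cc(C)c2O1 | intermediate
10 | 4-methylpent-3-en-1-ol | CC(C)=CCCO | starting material
11 | 4-methylpent-3-enal | CC(C)=CCC=O | intermediate
12 | (3S,4R)-3,7-dimethylocta-1,6-dien-4-yl diisopinocampheylborinate | C=C[C@H](C)[C@@H](CC=C(C)C)OB([C@@H]1C[C@@H]2C[C@H]([C@H]1C)C2(C)C)[C@@H]1C[C@@H]2C[C@H]([C@H]1C)C2(C)C | intermediate (not isolated)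
13 | (3S,4R)-3,7-dimethylocta-1,6-dien-4-ol | C=C[C@H](C)[C@H](O)CC=C(C)C | intermediate
14 | triethyl{[(3S,4R)-3,7-dimethylocta-1,6-dien-4-yl]oxy}silane | C=C[C@H](C)[C@H](O[Si](CC)(CC)CC)CC=C(C)C | intermediate
15 | 9-[(3S,4R)-3,7-dimethyl-4-(triethylsilyloxy)oct-6-en-1-yl]-9-borabicyclo[3.3.1]nonane | C(C[C@H](C)[C@H](O[Si](CC)(CC)CC)CC=C(C)C)B1C2CCCC1CCC2 | intermediate (not isolated)
16 | (3S,4R)-3,7-dimethyl-4-(triethylsilyloxy)oct-6-en-1-ol | OCC[C@H](C)[C@H](O[Si](CC)(CC)CC)CC=C(C)C | intermediate
17 | (3S,4R)-1-bromo-3,7-dimethyl-4-(triethylsilyloxy)oct-6-ene | BrCC[C@H](C)[C@H](O[Si](CC)(CC)CC)CC=C(C)C | intermediate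
18 | [(3S,4R)-3,7-dimethyl-4-(triethylsilyloxy)oct-6-en-1-yl]magnesium bromide | Br[Mg]CC[C@H](C)[C@H](O[Si](CC)(CC)CC)CC=C(C)C | intermediate (not isolated)
19 | (2R)-6-(tert-butyldimethylsilyloxy)-2,8-dimethyl-2-[(3E,8S,9R)-4,8,12-trimethyl-9-(triethylsilyloxy)trideca-3,11-dien-1-yl]chromane | CC(C)=CC[C@@H](O[Si](CC)(CC)CC)[C@@H](C)CCC/C(C)=C/CC[C@]1(C)CCc2cc(O[Si](C)(C)C(C)(C)C)cc(C)c2O1 | intermediate
20 | (2R)-6-(tert-butyldimethylsilyloxy)-2-[(3E,8S,9R)-9-hydroxy-4,8,12-trimethyltrideca-3,11-dien-1-yl]-2,8-dimethylchromane | CC(C)=CC[C@@H](O)[C@@H](C)CCC/C(C)=C/CC[C@]1(C)CCc2cc(O[Si](C)(C)C(C)(C)C)cc(C)c2O1 | intermediate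
21 | (2R)-6-(tert-butyldimethylsilyloxy)-2,8-dimethyl-2-[(3E,8S)-4,8,12-trimethyl-9-oxotrideca-3,11-dien-1-yl]chromane | CC(C)=CCC(=O)[C@@H](C)CCC/C(C)=C/CC[C@]1(C)CCc2cc(O[Si](C)(C)C(C)(C)C)cc(C)c2O1 | intermediate
22 | (2R)-2,8-dimethyl-2-[(3E,8S)-4,8,12-trimethyl-9-oxotrideca-3,11-dien-1-yl]chroman-6-ol | CC(C)=CCC(=O)[C@@H](C)CCC/C(C)=C/CC[C@]1(C)CCc2cc(O)cc(C)c2O1 | target

**Totals**

Total step count: 15. Longest linear sequence: 10 steps (steps 1–6 and 12–15); the C8 branch (steps 7–11) joins at step 12.

**Steps most likely to fail**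

1. Step 3. The 1,2-shift may run to the wrong terminus (oxygen instead of carbon migration, or a shift to the methyl-bearing carbon followed by further cationic reorganisation), or the tertiary ether may ionise and erode C2. The fallback closes the same O–aryl bond by palladium-catalysed etherification and places the phenol oxygen from the start; it sets out from 1 and comes back at 7. Commercial 2-bromo-1-iodo-3-methylbenzene is borylated at its only unhindered C–H ([Ir(cod)OMe]2, 4,4'-di-tert-butyl-2,2'-bipyridine, B2pin2) to 2-(4-bromo-3-iodo-5-methylphenyl)-4,4,5,5-tetramethyl-1,3,2-dioxaborolane F1. This is oxidised in the same pot (Oxone, aqueous acetone) to 4-bromo-3-iodo-5-methylphenol F2 and silylated (TBSCl, imidazole) to (4-bromo-3-iodo-5-methylphenoxy)(tert-butyl)dimethylsilane F3. Borane 3, made from 1 as in step 1, is coupled at the iodide (Pd(dppf)Cl2, aq. K3PO4) to (3R)-1-[2-bromo-5-(tert-butyldimethylsilyloxy)-3-methylphenyl]-3,7-dimethyloct-6-en-3-ol F4. Intramolecular Buchwald–Hartwig etherification (Pd(OAc)2, 2-(di-tert-butylphosphino)-1,1'-binaphthyl, Cs2CO3, toluene, 80 °C) then gives 7 with the carbinol C–O bond untouched.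

2. Step 12. The Grignard reagent may form poorly or couple with itself, and the copper intermediate may attack the allylic system at the γ-carbon (SN2') to give a branched 1,1-disubstituted olefin. The fallback replaces the organometallic coupling by sulfone alkylation and reductive desulfonylation; it sets out from 17 and 9 and comes back at 19. Bromide 17 is treated with PhSO2Na (DMF, 60 °C) to give [(3S,4R)-3,7-dimethyl-4-(triethylsilyloxy)oct-6-en-1-yl]sulfonylbenzene F5. Its α-lithio derivative (n-BuLi, THF, −78 °C) is alkylated by 9, strictly at CH2Br, to the C6'-phenylsulfonyl derivative of 19, F6 (both C6' epimers). The homoallylic sulfone is then removed with SmI2/HMPA (THF, −20 °C; MeOH), which cannot shift the olefin, to give 19.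

3. Step 5. The allylic oxidation may stall at low conversion, over-oxidise to the enal, or attack the benzylic C4 position. The fallback rebuilds the (E)-trisubstituted olefin by olefination instead of C–H oxidation; it sets out from 7 and comes back at 8. Ozonolysis of 7 (O3, CH2Cl2/MeOH, −78 °C, dye end-point; Me2S) gives 3-[(2S)-6-(tert-butyldimethylsilyloxy)-2,8-dimethylchroman-2-yl]propanal F7 (descriptor changes by priority only). Wittig reaction with the stabilised ylide ethyl 2-(triphenylphosphoranylidene)propanoate (toluene, 80 °C) should give ethyl (2E)-5-[(2R)-6-(tert-butyldimethylsilyloxy)-2,8-dimethylchroman-2-yl]-2-methylpent-2-enoate F8 with E selectivity. DIBAL-H (CH2Cl2, −78 °C) reduces it to 8.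

**Further compounds**

F1 | step 3 | 2-(4-bromo-3-iodo-5-methylphenyl)-4,4,5,5-tetramethyl-1,3,2-dioxaborolane | Cc1cc(B2OC(C)(C)C(C)(C)O2)cc(I)c1Br
F2 | step 3 | 4-bromo-3-iodo-5-methylphenol | Cc1cc(O)cc(I)c1Br
F3 | step 3 | (4-bromo-3-iodo-5-methylphenoxy)(tert-butyl)dimethylsilane | Cc1cc(O[Si](C)(C)C(C)(C)C)cc(I)c1Br
F4 | step 3 | (3R)-1-[2-bromo-5-(tert-butyldimethylsilyloxy)-3-methylphenyl]-3,7-dimethyloct-6-en-3-ol | Cc1cc(O[Si](C)(C)C(C)(C)C)cc(CC[C@](C)(O)CCC=C(C)C)c1Br
F5 | step 12 | [(3S,4R)-3,7-dimethyl-4-(triethylsilyloxy)oct-6-en-1-yl]sulfonylbenzene | O=S(=O)(CC[C@H](C)[C@H](O[Si](CC)(CC)CC)CC=C(C)C)c1ccccc1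
F6 | step 12 | (2R)-6-(tert-butyldimethylsilyloxy)-2,8-dimethyl-2-[(3E,8S,9R)-4,8,12-trimethyl-6-(phenylsulfonyl)-9-(triethylsilyloxy)trideca-3,11-dien-1-yl]chromane, both C6' epimers | CC(C)=CC[C@@H](O[Si](CC)(CC)CC)[C@@H](C)CC(C/C(C)=C/CC[C@]1(C)CCc2cc(O[Si](C)(C)C(C)(C)C)cc(C)c2O1)S(=O)(=O)c1ccccc1
F7 | step 5 | 3-[(2S)-6-(tert-butyldimethylsilyloxy)-2,8-dimethylchroman-2-yl]propanal | O=CCC[C@]1(C)CCc2cc(O[Si](C)(C)C(C)(C)C)cc(C)c2O1
F8 | step 5 | ethyl (2E)-5-[(2R)-6-(tert-butyldimethylsilyloxy)-2,8-dimethylchroman-2-yl]-2-methylpent-2-enoate | CCOC(=O)/C(C)=C/CC[C@]1(C)CCc2cc(O[Si](C)(C)C(C)(C)C)cc(C)c2O1
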